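The bond on which everything rests is C4–C5 of the butanolide ring (numbered O1, C2 carbonyl, C3 methylene-bearing, C4 carboxyl-bearing, C5 chain-bearing). C4 carries a vinyl donor (C3=CH2) and a carboxyl acceptor, and C5–H lies next to O1 and 1,5 to C4: the pattern of an intramolecular donor/acceptor carbene C–H insertion. The precursor is an achiral allyl alkyl ether, a tert-butyl vinyldiazoacetate with C2 still at the CH2 level so that O1 activates C5–H. A chiral dirhodium carboxylate closes the oxolane and should set both stereocentres (cis) in one operation. Allylic oxidation of C2 and acid deprotection finish the synthesis.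

Key step: step 6

Remarks: The ring numbering above (O1, C2, C3, C4, C5) is used in all Why lines; systematic names use oxolane numbering, in which the target is the cis (2S,3S) acid. Assumption: the (S)-configured catalyst is taken to give the (2S,3S) product; if the sense of induction proves opposite, the mirror-image catalyst Rh2(R-PTTL)4 is used.

Step 1
Reactants: 1 ω-pentadecalactone (oxacyclohexadecan-2-one)
Product: 3 16-hydroxyhexadecan-2-one, via Weinreb amide 2 (not isolated)
Conditions: MeNH(OMe)·HCl, i-PrMgCl, THF, −20 °C; then MeMgBr, 0 °C; aq. NH4Cl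
Reagents that add atoms: methylmagnesium bromide, C[Mg]Br
Why: The chloromagnesium amide opens the macrolactone to Weinreb amide 2, whose magnesium chelate takes up one methyl group and releases the methyl ketone only on work-up (Weinreb ketone synthesis).

Step 2
Reactants: 3 16-hydroxyhexadecan-2-one
Product: 4 14-(2-methyl-1,3-dioxolan-2-yl)tetradecan-1-ol
Conditions: HOCH2CH2OH, p-TsOH (cat.), toluene, reflux, Dean–Stark
Reagents that add atoms: ethane-1,2-diol, OCCO
Why: Acid-catalysed ketalisation with azeotropic removal of water masks the enolisable methyl ketone as a dioxolane that should withstand NaH, the zinc enolate, DBU, the rhodium carbene and the chromium oxidant, while the primary alcohol stays free.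

Step 3
Reactants: 4 14-(2-methyl-1,3-dioxolan-2-yl)tetradecan-1-ol; 5 2,3-dibromoprop-1-ene
Product: 6 2-[14-(2-bromoprop-2-en-1-yloxy)tetradecyl]-2-methyl-1,3-dioxolane
Conditions: NaH, THF/DMF, 0 °C; then 5 (1.5 equiv), Bu4NI (cat.), rt
Reagents that add atoms: none
Why: Williamson ether synthesis: the primary alkoxide displaces the allylic bromide of 5 by SN2 while the vinylic bromide is inert, which installs O1–C2 and the future C3=CH2.

Step 4
Reactants: 6 2-[14-(2-bromoprop-2-en-1-yloxy)tetradecyl]-2-methyl-1,3-dioxolane; 7 (2-tert-butoxy-2-oxoethyl)zinc bromide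
Product: 8 tert-butyl 3-({[14-(2-methyl-1,3-dioxolan-2-yl)tetradecyl]oxy}methyl)but-3-enoate
Conditions: Pd(P(t-Bu)3)2 (3 mol %), THF, rt
Reagents that add atoms: none
Why: Negishi-type coupling of a Reformatsky reagent: oxidative addition of the vinyl bromide to zerovalent palladium, transmetalation of the zinc enolate through carbon and reductive elimination give the beta,gamma-unsaturated ester that brings in C4 and its carboxyl.

Step 5
Reactants: 8 tert-butyl 3-({[14-(2-methyl-1,3-dioxolan-2-yl)tetradecyl]oxy}methyl)but-3-enoate
Product: 9 tert-butyl 2-diazo-3-({[14-(2-methyl-1,3-dioxolan-2-yl)tetradecyl]oxy}methyl)but-3-enoate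
Conditions: p-ABSA, DBU, MeCN, 0 °C; cold filtration through silica, used at once
Reagents that add atoms: 4-acetamidobenzenesulfonyl azide (p-ABSA), CC(=O)Nc1ccc(cc1)S(=O)(=O)N=[N+]=[N-]
Why: Regitz diazo transfer: DBU forms the dienolate of the allylic ester CH2, which attacks the sulfonyl azide at the alpha carbon and loses the sulfonamide to give the vinyldiazoacetate.

Step 6
Reactants: 9 tert-butyl 2-diazo-3-({[14-(2-methyl-1,3-dioxolan-2-yl)tetradecyl]oxy}methyl)but-3-enoate
Product: 10 tert-butyl (2S,3S)-4-methylidene-2-[13-(2-methyl-1,3-dioxolan-2-yl)tridecyl]oxolane-3-carboxylate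
Conditions: Rh2(S-PTTL)4 (1 mol %), toluene, −60 °C, slow addition of 9, then −20 °C
Reagents that add atoms: none
Why: Proposed new method: the dirhodium carboxylate (dirhodium tetrakis[N-phthaloyl-(S)-tert-leucinate]) expels N2 from 9 to give a rhodium-bound carbene at C4, stabilised by the C3=CH2 vinyl donor and the ester acceptor, and this electrophilic carbon inserts into the hydridic C5–H bond next to O1 through a concerted, asynchronous three-centre transition state, so that C4–C5 forms with retention at C5. The closest known reaction type is the enantioselective intramolecular 1,5 C–H insertion of aryldiazoacetates into ether alpha C–H bonds, which gives cis-2-substituted 3-alkoxycarbonyl-2,3-dihydrobenzofurans with this catalyst family, together with the 1,5 insertion of alkyl alpha-diazo esters into ether C–H bonds to give oxolane-3-carboxylates; a vinyl donor with an sp3 carbon (C2) in the tether has not been shown. The oxolane closes in the 1,5-insertion mode through a five-membered cyclic transition state (C4–C3–C2–O1–C5). The catalyst picks one of the two enantiotopic hydrogens of the OCH2 group and so fixes C5, and C4 is fixed in the same transition state, in which the long chain points away from the catalyst wall and the ester lies perpendicular to the carbene plane, the arrangement that leads to the cis product in the dihydrobenzofuran series. The step needs site selectivity for C5–H over the tert-butyl C–H bonds, over closure of the vinylcarbene to a cyclopropene and over carbene dimerisation, and the ether oxygen, the five-membered transition state, slow addition and low temperature should secure it. The cis relationship and the absolute sense rest on analogy and are to be confirmed on 10 before it is carried on.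

Step 7
Reactants: 10 tert-butyl (2S,3S)-4-methylidene-2-[13-(2-methyl-1,3-dioxolan-2-yl)tridecyl]oxolane-3-carboxylate
Product: 11 tert-butyl (2S,3S)-4-methylidene-2-[13-(2-methyl-1,3-dioxolan-2-yl)tridecyl]-5-oxooxolane-3-carboxylate
Conditions: CrO3·2C5H5N (Collins reagent, excess), CH2Cl2, rt
Reagents that add atoms: chromium trioxide (as its bis-pyridine complex), O=[Cr](=O)=O
Why: Allylic oxidation by hexavalent chromium: the ring CH2 at C2 is both allylic and alpha to the ether oxygen and should be oxidised to the lactone carbonyl, as is known for 3-methylideneoxolanes, while the tertiary C4–H next to the ester is deactivated and neither stereocentre is touched.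

Step 8
Reactants: 11 tert-butyl (2S,3S)-4-methylidene-2-[13-(2-methyl-1,3-dioxolan-2-yl)tridecyl]-5-oxooxolane-3-carboxylate
Product: 13 allo-pertusaric acid, via keto tert-butyl ester 12 (not isolated)
Conditions: TFA/CH2Cl2/H2O, 0 °C to rt
Reagents that add atoms: water, O
Why: Aqueous trifluoroacetic acid first hydrolyses the dioxolane to the methyl ketone (12) and then cleaves the tert-butyl ester by the E1 path with loss of 2-methylpropene; no base is present, so the cis C4 centre and the exocyclic alkene should be kept.

Compound list
1 | ω-pentadecalactone (oxacyclohexadecan-2-one) | O=C1CCCCCCCCCCCCCCO1 | starting material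
2 | 15-hydroxy-N-methoxy-N-methylpentadecanamide (Weinreb amide, not isolated) | CON(C)C(=O)CCCCCCCCCCCCCCO | intermediate
3 | 16-hydroxyhexadecan-2-one | CC(=O)CCCCCCCCCCCCCCO | intermediate
4 | 14-(2-methyl-1,3-dioxolan-2-yl)tetradecan-1-ol | OCCCCCCCCCCCCCCC1(C)OCCO1 | intermediate
5 | 2,3-dibromoprop-1-ene | C=C(Br)CBr | starting material
6 | 2-[14-(2-bromoprop-2-en-1-yloxy)tetradecyl]-2-methyl-1,3-dioxolane | C=C(Br)COCCCCCCCCCCCCCCC1(C)OCCO1 | intermediate
7 | (2-tert-butoxy-2-oxoethyl)zinc bromide (Reformatsky reagent, commercial solution) | CC(C)(C)OC(=O)C[Zn]Br | starting material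
8 | tert-butyl 3-({[14-(2-methyl-1,3-dioxolan-2-yl)tetradecyl]oxy}methyl)but-3-enoate | C=C(CC(=O)OC(C)(C)C)COCCCCCCCCCCCCCCC1(C)OCCO1 | intermediate
9 | tert-butyl 2-diazo-3-({[14-(2-methyl-1,3-dioxolan-2-yl)tetradecyl]oxy}methyl)but-3-enoate | C=C(COCCCCCCCCCCCCCCC1(C)OCCO1)C(=[N+]=[N-])C(=O)OC(C)(C)C | intermediate
10 | tert-butyl (2S,3S)-4-methylidene-2-[13-(2-methyl-1,3-dioxolan-2-yl)tridecyl]oxolane-3-carboxylate (cis) | C=C1CO[C@@H](CCCCCCCCCCCCCC2(C)OCCO2)[C@H]1C(=O)OC(C)(C)C | intermediate
11 | tert-butyl (2S,3S)-4-methylidene-2-[13-(2-methyl-1,3-dioxolan-2-yl)tridecyl]-5-oxooxolane-3-carboxylate (cis) | C=C1C(=O)O[C@@H](CCCCCCCCCCCCCC2(C)OCCO2)[C@H]1C(=O)OC(C)(C)C | intermediate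
12 | tert-butyl (2S,3S)-4-methylidene-5-oxo-2-(14-oxopentadecyl)oxolane-3-carboxylate (not isolated) | C=C1C(=O)O[C@@H](CCCCCCCCCCCCCC(C)=O)[C@H]1C(=O)OC(C)(C)C | intermediate
13 | allo-pertusaric acid, (2S,3S)-4-methylidene-5-oxo-2-(14-oxopentadecyl)oxolane-3-carboxylic acid | C=C1C(=O)O[C@@H](CCCCCCCCCCCCCC(C)=O)[C@H]1C(=O)O | target

Total step count: 8. Longest linear sequence: 8 steps (from 1).

Steps most likely to fail

Step 6 (proposed new method). The insertion may show poor cis/trans or facial selectivity, or the vinylcarbene may be diverted into cyclopropene formation or dimerisation. The fallback makes C4–C5 by known intermolecular allylation and closes the ring by lactonisation; it sets out from 4 and comes back to the route at 13. Dess–Martin oxidation of 4 should give 14-(2-methyl-1,3-dioxolan-2-yl)tetradecanal F1. Barbier allylation of F1 with the catalogue reagent dimethyl (Z)-2-(bromomethyl)but-2-enedioate (indium powder, THF/H2O, rt; SE2' attack through the ester-bearing carbon) should give the syn adduct dimethyl (2S)-2-[(1S)-1-hydroxy-14-(2-methyl-1,3-dioxolan-2-yl)tetradecyl]-3-methylidenebutanedioate F2 as the racemate. F2 should lactonise on standing or on silica to methyl (2S,3S)-4-methylidene-2-[13-(2-methyl-1,3-dioxolan-2-yl)tridecyl]-5-oxooxolane-3-carboxylate F3, also racemic. F3 is separated from the trans isomer by chromatography and from its mirror image by preparative HPLC on a chiral stationary phase. Hydrolysis of the methyl ester and the dioxolane (6 M HCl, 2-butanone, reflux) then gives 13.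

Step 5. DBU may move the double bond of 8 into conjugation before diazo transfer, and 9 may cyclise thermally to a pyrazole during isolation. The fallback attaches the diazo carbon by cross-coupling under near-neutral conditions; it sets out from 6 and comes back at 9, so that 8 is bypassed. Copper-catalysed halogen exchange (CuI, NaI, N,N'-dimethylethane-1,2-diamine, dioxane, 110 °C) should give 2-[14-(2-iodoprop-2-en-1-yloxy)tetradecyl]-2-methyl-1,3-dioxolane F4. Coupling of F4 with tert-butyl diazoacetate (Pd(PPh3)4, Et3N, Bu4NBr, MeCN, rt) proceeds by insertion of zerovalent palladium into the C–I bond, palladation of the diazoacetate at carbon and reductive elimination with the diazo group kept. It should give 9, which is passed cold and without concentration into step 6.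

Step 7. Over-oxidation, pyridine-induced migration of the exocyclic double bond into the ring, or epimerisation at C4 may occur. The fallback splits the oxidation into an ene-type hydroxylation and a base-free lactol oxidation; it sets out from 10 and comes back at 11. SeO2 (cat.) with t-BuOOH in CH2Cl2 should hydroxylate the ring CH2 at C2 (ene reaction, then 2,3-sigmatropic shift, CH2 preferred over the tertiary C4–H) to give tert-butyl (2S,3S)-5-hydroxy-4-methylidene-2-[13-(2-methyl-1,3-dioxolan-2-yl)tridecyl]oxolane-3-carboxylate F5 as a mixture of anomers. MnO2 in CH2Cl2 should then oxidise the allylic lactol F5 to 11.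

Further compounds
F1 | step 6 | 14-(2-methyl-1,3-dioxolan-2-yl)tetradecanal | O=CCCCCCCCCCCCCCC1(C)OCCO1
F2 | step 6 | dimethyl (2S)-2-[(1S)-1-hydroxy-14-(2-methyl-1,3-dioxolan-2-yl)tetradecyl]-3-methylidenebutanedioate (formed as racemate, enantiomer leading to F3 drawn) | C=C(C(=O)OC)[C@H](C(=O)OC)[C@@H](O)CCCCCCCCCCCCCC1(C)OCCO1
F3 | step 6 | methyl (2S,3S)-4-methylidene-2-[13-(2-methyl-1,3-dioxolan-2-yl)tridecyl]-5-oxooxolane-3-carboxylate (formed as racemate, resolved) | C=C1C(=O)O[C@@H](CCCCCCCCCCCCCC2(C)OCCO2)[C@H]1C(=O)OC
F4 | step 5 | 2-[14-(2-iodoprop-2-en-1-yloxy)tetradecyl]-2-methyl-1,3-dioxolane | C=C(I)COCCCCCCCCCCCCCCC1(C)OCCO1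
F5 | step 7 | tert-butyl (2S,3S)-5-hydroxy-4-methylidene-2-[13-(2-methyl-1,3-dioxolan-2-yl)tridecyl]oxolane-3-carboxylate (mixture of anomers) | C=C1C(O)O[C@@H](CCCCCCCCCCCCCC2(C)OCCO2)[C@H]1C(=O)OC(C)(C)C
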